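**Strategy.** The dihydrofuran ring (O1, C2, C3, C3a, C7a) is disconnected at C3a–C3 and O1–C7a. C7a, the oxygen-bearing aryl carbon, lies between C7 (methoxy) and C3a, so an aryl iodide carrying iodine at C7a has one blocked and one free ortho position, exactly what a palladium/norbornene relay needs: the CH2 of a terminal epoxide alkylates C3a and the liberated alkoxide closes onto C7a, building the ring and both bonds in one operation while C2 retains the epoxide configuration. The partners are 1-iodo-2,3-dimethoxybenzene and the (S)-epoxide of benzyl-protected 2-methylbut-3-en-2-ol; a benzyl ether is used because a silyl ether could migrate to the adjacent alkoxide. The cis C3 oxygen is added afterwards by alcohol-directed C–H silylation.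

Key step: step 4

Assumption: the (R,R)-configured (salen)Co(OAc) is taken to leave the (S)-epoxide, by analogy with other terminal epoxides; if the sense proved opposite, the mirror-image catalyst would be used. Benzofuran numbering is used throughout.

Step 1
Reactants: 1 2-methylbut-3-en-2-ol
Product: 2 {[(2-methylbut-3-en-2-yl)oxy]methyl}benzene (benzyl ether of 1)
Conditions: NaH, BnBr, Bu4NI (cat.), THF, 0 °C to 60 °C
Reagents that add atoms: benzyl bromide, BrCc1ccccc1
Why: Williamson ether synthesis, in which the sodium alkoxide of the tertiary alcohol is benzylated by SN2 at an unhindered benzylic bromide; the benzyl ether, unlike a silyl ether, cannot shift to a neighbouring alkoxide later, and no stereocentre is formed.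

Step 2
Reactants: 2 {[(2-methylbut-3-en-2-yl)oxy]methyl}benzene
Product: 3 rac-2-[2-(benzyloxy)propan-2-yl]oxirane
Conditions: mCPBA, CH2Cl2, rt to 40 °C
Reagents that add atoms: 3-chloroperoxybenzoic acid (mCPBA), OOC(=O)c1cccc(Cl)c1
Why: Prilezhaev epoxidation of the only alkene should give the racemic terminal epoxide, the benzyl ether being inert to the peracid.

Step 3
Reactants: 3 rac-2-[2-(benzyloxy)propan-2-yl]oxirane
Product: 4 (S)-2-[2-(benzyloxy)propan-2-yl]oxirane
Conditions: (R,R)-(salen)Co(OAc) (2 mol%), H2O (0.55 equiv), THF, 0 °C to rt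
Reagents that add atoms: none
Why: Jacobsen hydrolytic kinetic resolution, in which the chiral cobalt complex hydrates the R epoxide at its CH2 terminus far faster than the S epoxide, so that at slightly more than half conversion the unreacted ether should be the S enantiomer that fixes C2 of the target; the lipophilic epoxide is separated from the polar diol by chromatography or distillation.

Step 4
Reactants: 4 (S)-2-[2-(benzyloxy)propan-2-yl]oxirane (1.5 equiv); 5 1-iodo-2,3-dimethoxybenzene
Product: 6 (2S)-2-[2-(benzyloxy)propan-2-yl]-6,7-dimethoxy-2,3-dihydrobenzofuran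
Conditions: Pd(OAc)2 (10 mol%), XPhos (20 mol%), potassium 5-norbornene-2-carboxylate (50 mol%), K2CO3, NMP, 70 °C
Reagents that add atoms: none
Why: Catellani-type palladium/norbornene relay: oxidative addition of 5 to zerovalent palladium, norbornene insertion and C–H palladation at the only free ortho position give an aryl–norbornyl palladacycle of divalent palladium, which opens the epoxide at its CH2 terminus in an SN2-like oxidative addition (tetravalent palladium) and forms C3a–C3 by reductive elimination. With both ortho positions now substituted, norbornene is expelled by β-carbon elimination and the tethered alkoxide binds the arylpalladium centre. The dihydrofuran ring is then closed by aryl C–O reductive elimination from this six-membered oxapalladacycle, a five-membered ring closure that forms O1–C7a. The closest known reaction type is the palladium/norbornene annulation of ortho-substituted aryl iodides with terminal epoxides to 2-substituted 2,3-dihydrobenzofurans. No stereocentre is created, and C2 keeps the S configuration of 4 because its C–O bond is never broken. The selectivity needed is positional: the C7 methoxy group blocks one ortho position so that alkylation can occur only at C3a and norbornene leaves after one alkylation, the quaternary neighbour directs attack to the epoxide CH2, and the non-migrating benzyl ether leaves only the secondary alkoxide available for ring closure.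

Step 5
Reactants: 6 (2S)-2-[2-(benzyloxy)propan-2-yl]-6,7-dimethoxy-2,3-dihydrobenzofuran
Product: 7 2-[(2S)-6,7-dimethoxy-2,3-dihydrobenzofuran-2-yl]propan-2-ol
Conditions: H2 (1 atm), Pd/C, EtOAc, rt
Reagents that add atoms: none
Why: Catalytic hydrogenolysis of the benzyl ether should release the tertiary alcohol, since the heterocycle has no benzylic C–O bond and no other reducible group, and C2 is not touched.

Step 6
Reactants: 7 2-[(2S)-6,7-dimethoxy-2,3-dihydrobenzofuran-2-yl]propan-2-ol
Product: 9 cis-fused oxasilolane in which an SiEt2 unit links the side-chain oxygen to C3 of the 6,7-dimethoxy-2,3-dihydrobenzofuran (H-2 and H-3 cis), via diethylhydridosilyl ether 8 (not isolated)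
Conditions: Et2SiH2, [Ir(cod)OMe]2 (cat.), THF, rt; then [Ir(cod)OMe]2 (cat.), 3,4,7,8-tetramethyl-1,10-phenanthroline, norbornene, THF, 120 °C
Reagents that add atoms: diethylsilane, CC[SiH2]CC
Why: Hydroxyl-directed iridium-catalysed C–H silylation: dehydrogenative coupling of the tertiary alcohol with diethylsilane gives the hydridosilyl ether, whose Si–H is delivered to the only C–H bonds γ to oxygen, those at C3 (the methyl groups are β and cannot give a five-membered ring), with norbornene as hydrogen acceptor; the new oxasilolane is fused to the dihydrofuran across C2–C3 and can only be cis-fused, which places silicon on C3 on the face of the C2 side chain and so sets the C3 stereocentre.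

Step 7
Reactants: 9 cis-fused oxasilolane
Product: 10 (2S,3R)-2-(2-hydroxypropan-2-yl)-6,7-dimethoxy-2,3-dihydrobenzofuran-3-ol (cis diol)
Conditions: H2O2 (30% aq), KHCO3, THF/MeOH, 50 °C
Reagents that add atoms: hydrogen peroxide, OO
Why: Tamao–Fleming oxidation, in which peroxide adds to silicon and the benzylic carbon migrates from silicon to oxygen with retention, so the cis relation set in step 6 is carried into the diol; fluoride is left out to avoid benzylic protodesilylation.

Step 8
Reactants: 10 (2S,3R)-2-(2-hydroxypropan-2-yl)-6,7-dimethoxy-2,3-dihydrobenzofuran-3-ol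
Product: 11 (2S,3R)-5-bromo-2-(2-hydroxypropan-2-yl)-6,7-dimethoxy-2,3-dihydrobenzofuran-3-ol
Conditions: NBS (1.0 equiv), MeCN, 0 °C
Reagents that add atoms: N-bromosuccinimide, O=C1CCC(=O)N1Br
Why: Electrophilic aromatic bromination should occur at C5, which is para to O1 and ortho to the C6 methoxy group, whereas C4 is para only to the twisted, weakly donating C7 methoxy group.

Step 9
Reactants: 11 (2S,3R)-5-bromo-2-(2-hydroxypropan-2-yl)-6,7-dimethoxy-2,3-dihydrobenzofuran-3-ol
Product: 13 1-[(2S,3R)-3-hydroxy-2-(2-hydroxypropan-2-yl)-6,7-dimethoxy-2,3-dihydrobenzofuran-5-yl]ethan-1-one, via 5-(1-ethoxyvinyl) enol ether 12 (not isolated)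
Conditions: tributyl(1-ethoxyvinyl)stannane, Pd(PPh3)4 (5 mol%), toluene, 100 °C; then 1 M HCl, THF, 0 °C
Reagents that add atoms: tributyl(1-ethoxyvinyl)stannane, CCCC[Sn](CCCC)(CCCC)C(=C)OCC; water, O
Why: Stille coupling with an acetyl-anion equivalent tolerates the free diol, and the aryl enol ether should be hydrolysed by cold dilute acid much faster than the benzylic alcohol can ionise.

Step 10
Reactants: 13 1-[(2S,3R)-3-hydroxy-2-(2-hydroxypropan-2-yl)-6,7-dimethoxy-2,3-dihydrobenzofuran-5-yl]ethan-1-one; 14 angelic acid ((Z)-2-methylbut-2-enoic acid)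
Product: 16 (2S,3R)-5-acetyl-2-(2-hydroxypropan-2-yl)-6,7-dimethoxy-2,3-dihydrobenzofuran-3-yl (Z)-2-methylbut-2-enoate, via angelic 2,4,6-trichlorobenzoic anhydride 15 (not isolated)
Conditions: 2,4,6-trichlorobenzoyl chloride, Et3N, toluene, rt; then 13, 75 °C
Reagents that add atoms: none
Why: Yamaguchi esterification without DMAP, in which the secondary benzylic hydroxyl attacks the less hindered angeloyl carbonyl of the mixed anhydride while the tertiary hydroxyl stays free; leaving out a nucleophilic catalyst avoids Z to E isomerisation to the tiglate, and C3 reacts at oxygen and keeps its configuration.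

Step 11
Reactants: 16 (2S,3R)-5-acetyl-2-(2-hydroxypropan-2-yl)-6,7-dimethoxy-2,3-dihydrobenzofuran-3-yl (Z)-2-methylbut-2-enoate
Product: 17 (2R,3R)-5-acetyl-6,7-dimethoxy-2-(prop-1-en-2-yl)-2,3-dihydrobenzofuran-3-yl (Z)-2-methylbut-2-enoate (target, cis)
Conditions: methyl N-(triethylammoniosulfonyl)carbamate (Burgess reagent), toluene, 50 °C
Reagents that add atoms: none
Why: Burgess dehydration, in which the tertiary alcohol forms a sulfamate that undergoes thermal syn elimination with one of six methyl hydrogens in preference to the single C2–H, under neutral conditions that spare the angelate, the ketone and the benzylic ester; no stereocentre is touched, and the C2 descriptor changes from S to R only through the priority rules.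

**Compound list**

1 | 2-methylbut-3-en-2-ol | C=CC(C)(C)O | starting material
2 | {[(2-methylbut-3-en-2-yl)oxy]methyl}benzene | C=CC(C)(C)OCc1ccccc1 | intermediate
3 | rac-2-[2-(benzyloxy)propan-2-yl]oxirane | CC(C)(OCc1ccccc1)C1CO1 | intermediate
4 | (S)-2-[2-(benzyloxy)propan-2-yl]oxirane | CC(C)(OCc1ccccc1)[C@@H]1CO1 | intermediate
5 | 1-iodo-2,3-dimethoxybenzene | COc1cccc(I)c1OC | starting material
6 | (2S)-2-[2-(benzyloxy)propan-2-yl]-6,7-dimethoxy-2,3-dihydrobenzofuran | CC(C)(OCc1ccccc1)[C@@H]1Cc2ccc(OC)c(OC)c2O1 | intermediate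
7 | 2-[(2S)-6,7-dimethoxy-2,3-dihydrobenzofuran-2-yl]propan-2-ol | CC(C)(O)[C@@H]1Cc2ccc(OC)c(OC)c2O1 | intermediate
8 | diethyl({2-[(2S)-6,7-dimethoxy-2,3-dihydrobenzofuran-2-yl]propan-2-yl}oxy)silane (hydridosilyl ether, formed in the flask) | CC(C)(O[SiH](CC)CC)[C@@H]1Cc2ccc(OC)c(OC)c2O1 | intermediate
9 | cis-fused oxasilolane: 2,2-diethyl-1,2-oxasilolane ring with silicon on C3 and oxygen on the CMe2 carbon attached to C2 of 6,7-dimethoxy-2,3-dihydrobenzofuran | CC1(C)O[Si](CC)(CC)[C@@H]2c3ccc(OC)c(OC)c3O[C@H]12 | intermediate
10 | (2S,3R)-2-(2-hydroxypropan-2-yl)-6,7-dimethoxy-2,3-dihydrobenzofuran-3-ol | CC(C)(O)[C@H]1Oc2c(ccc(OC)c2OC)[C@H]1O | intermediate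
11 | (2S,3R)-5-bromo-2-(2-hydroxypropan-2-yl)-6,7-dimethoxy-2,3-dihydrobenzofuran-3-ol | CC(C)(O)[C@H]1Oc2c(cc(Br)c(OC)c2OC)[C@H]1O | intermediate
12 | (2S,3R)-5-(1-ethoxyvinyl)-2-(2-hydroxypropan-2-yl)-6,7-dimethoxy-2,3-dihydrobenzofuran-3-ol (formed in the flask) | CC(C)(O)[C@H]1Oc2c(cc(C(=C)OCC)c(OC)c2OC)[C@H]1O | intermediate
13 | 1-[(2S,3R)-3-hydroxy-2-(2-hydroxypropan-2-yl)-6,7-dimethoxy-2,3-dihydrobenzofuran-5-yl]ethan-1-one | CC(C)(O)[C@H]1Oc2c(cc(C(C)=O)c(OC)c2OC)[C@H]1O | intermediate
14 | angelic acid, (Z)-2-methylbut-2-enoic acid | C/C=C(/C)C(=O)O | starting material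
15 | (Z)-2-methylbut-2-enoic 2,4,6-trichlorobenzoic anhydride (formed in the flask) | C/C=C(/C)C(=O)OC(=O)c1c(Cl)cc(Cl)cc1Cl | intermediate
16 | (2S,3R)-5-acetyl-2-(2-hydroxypropan-2-yl)-6,7-dimethoxy-2,3-dihydrobenzofuran-3-yl (Z)-2-methylbut-2-enoate | CC(C)(O)[C@H]1Oc2c(cc(C(C)=O)c(OC)c2OC)[C@H]1OC(=O)/C(C)=C\C | intermediate
17 | (2R,3R)-5-acetyl-6,7-dimethoxy-2-(prop-1-en-2-yl)-2,3-dihydrobenzofuran-3-yl (Z)-2-methylbut-2-enoate (CNP0113631.1) | C=C(C)[C@H]1Oc2c(cc(C(C)=O)c(OC)c2OC)[C@H]1OC(=O)/C(C)=C\C | target

**Step count.** Total: 11 steps. Longest linear sequence: 11 steps, from 2-methylbut-3-en-2-ol; compounds 5 and 14 are commercial.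

**Steps most likely to fail**

1. Step 6. Insertion into the secondary benzylic C–H bond may be too slow, so that the hydridosilyl ether is lost by redistribution or hydrolysis and alcohol 7 is returned. The fallback replaces metal-catalysed C–H silylation by a carbamate-directed radical relay (Hofmann–Löffler–Freytag-type 1,6-hydrogen transfer) and sets out from alcohol 7.
   - NBS in MeCN would first occupy C5 and give 2-[(2S)-5-bromo-6,7-dimethoxy-2,3-dihydrobenzofuran-2-yl]propan-2-ol F1, so that the later N–Br reagent does not attack the ring.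
   - The sodium alkoxide of F1 (NaH, THF) and 2,2,2-trifluoroethyl isocyanate would give the tertiary N-(2,2,2-trifluoroethyl)carbamate F2.
   - Acetyl hypobromite would give the N-bromocarbamate F3. Its photolysis with CBr4 generates the nitrogen radical, which abstracts the benzylic C3–H through a seven-membered transition state; bromine transfer would give the C3 bromide F4 as both epimers.
   - Ag2CO3 would ionise the bromide. The carbamate carbonyl oxygen is held on the face of the C2 side chain and can close only the cis-fused six-membered ring, the cyclic iminocarbonate F5.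
   - Mild aqueous acid would hydrolyse F5 to the cis-fused cyclic carbonate F6, and K2CO3 in MeOH would release bromo diol 11, where the route continues at step 9.

2. Step 4. The arylpalladium species may terminate at the ipso carbon before ortho alkylation (hydrodeiodination or direct coupling), or the hindered epoxide may open too slowly and the palladacycle decays. The fallback is the classical phenoxide–epoxide ring closure, forming O1–C2 in place of O1–C7a, and sets out from aryl iodide 5.
   - Copper-catalysed hydroxylation (CuI, 1,10-phenanthroline, KOH, DMSO/H2O, 100 °C) would give 2,3-dimethoxyphenol F7.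
   - Ortho C-prenylation of its sodium salt (NaH, prenyl bromide, toluene) at the only free ortho position would give 2,3-dimethoxy-6-(3-methylbut-2-en-1-yl)phenol F8.
   - Acetylation (Ac2O, pyridine) would give the aryl acetate F9, which protects the electron-rich phenol from the oxidant.
   - Shi epoxidation with the D-fructose-derived ketone (Oxone, K2CO3, MeCN/H2O, 0 °C) is expected to give the (R)-epoxide, 6-{[(2R)-3,3-dimethyloxiran-2-yl]methyl}-2,3-dimethoxyphenyl acetate F10.
   - K2CO3 in MeOH would cleave the acetate, and the phenoxide would open the epoxide at its secondary carbon in a five-membered exo closure with inversion. This gives alcohol 7, where the route continues at step 6.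

3. Step 11. The tertiary sulfamate may ionise and be captured by the neighbouring ester carbonyl, elimination may run towards C2, or angelic acid may be lost across C2–C3 with aromatisation to the benzofuran. The fallback carries out the dehydration before the ester is present and sets out from ketone diol 13.
   - TBSCl and imidazole in DMF would silylate only the secondary hydroxyl and give 1-[(2S,3R)-3-(tert-butyldimethylsilyloxy)-2-(2-hydroxypropan-2-yl)-6,7-dimethoxy-2,3-dihydrobenzofuran-5-yl]ethan-1-one F11.
   - Dehydration (Burgess reagent, or SOCl2/pyridine at 0 °C) would give the isopropenyl silyl ether 1-[(2R,3R)-3-(tert-butyldimethylsilyloxy)-6,7-dimethoxy-2-(prop-1-en-2-yl)-2,3-dihydrobenzofuran-5-yl]ethan-1-one F12. A silyl ether cannot participate and is a poor leaving group.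
   - TBAF buffered with AcOH in THF would give the cis alcohol 1-[(2R,3R)-3-hydroxy-6,7-dimethoxy-2-(prop-1-en-2-yl)-2,3-dihydrobenzofuran-5-yl]ethan-1-one F13.
   - Esterification of F13 with the mixed anhydride of angelic acid, as in step 10, would give target 17.

**Further compounds**

F1 | step 6 | 2-[(2S)-5-bromo-6,7-dimethoxy-2,3-dihydrobenzofuran-2-yl]propan-2-ol | CC(C)(O)[C@@H]1Cc2cc(Br)c(OC)c(OC)c2O1
F2 | step 6 | 2-[(2S)-5-bromo-6,7-dimethoxy-2,3-dihydrobenzofuran-2-yl]propan-2-yl N-(2,2,2-trifluoroethyl)carbamate | CC(C)(OC(=O)NCC(F)(F)F)[C@@H]1Cc2cc(Br)c(OC)c(OC)c2O1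
F3 | step 6 | N-bromo derivative of carbamate F2 | CC(C)(OC(=O)N(Br)CC(F)(F)F)[C@@H]1Cc2cc(Br)c(OC)c(OC)c2O1
F4 | step 6 | C3 bromide of carbamate F2 (both C3 epimers, C2 unchanged) | CC(C)(OC(=O)NCC(F)(F)F)[C@@H]1C(Br)c2cc(Br)c(OC)c(OC)c2O1
F5 | step 6 | cis-fused six-membered cyclic N-(2,2,2-trifluoroethyl)iminocarbonate spanning the side-chain oxygen and C3 of the 5-bromo compound | CC1(C)OC(=NCC(F)(F)F)O[C@@H]2c3cc(Br)c(OC)c(OC)c3O[C@H]12
F6 | step 6 | cis-fused six-membered cyclic carbonate spanning the side-chain oxygen and C3 of the 5-bromo compound | CC1(C)OC(=O)O[C@@H]2c3cc(Br)c(OC)c(OC)c3O[C@H]12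
F7 | step 4 | 2,3-dimethoxyphenol | COc1cccc(O)c1OC
F8 | step 4 | 2,3-dimethoxy-6-(3-methylbut-2-en-1-yl)phenol | COc1ccc(CC=C(C)C)c(O)c1OC
F9 | step 4 | 2,3-dimethoxy-6-(3-methylbut-2-en-1-yl)phenyl acetate | COc1ccc(CC=C(C)C)c(OC(C)=O)c1OC
F10 | step 4 | 6-{[(2R)-3,3-dimethyloxiran-2-yl]methyl}-2,3-dimethoxyphenyl acetate | CC1(C)O[C@@H]1Cc1ccc(OC)c(OC)c1OC(C)=O
F11 | step 11 | 1-[(2S,3R)-3-(tert-butyldimethylsilyloxy)-2-(2-hydroxypropan-2-yl)-6,7-dimethoxy-2,3-dihydrobenzofuran-5-yl]ethan-1-one | CC(C)(O)[C@H]1Oc2c(cc(C(C)=O)c(OC)c2OC)[C@H]1O[Si](C)(C)C(C)(C)C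
F12 | step 11 | 1-[(2R,3R)-3-(tert-butyldimethylsilyloxy)-6,7-dimethoxy-2-(prop-1-en-2-yl)-2,3-dihydrobenzofuran-5-yl]ethan-1-one | C=C(C)[C@H]1Oc2c(cc(C(C)=O)c(OC)c2OC)[C@H]1O[Si](C)(C)C(C)(C)C
F13 | step 11 | 1-[(2R,3R)-3-hydroxy-6,7-dimethoxy-2-(prop-1-en-2-yl)-2,3-dihydrobenzofuran-5-yl]ethan-1-one | C=C(C)[C@H]1Oc2c(cc(C(C)=O)c(OC)c2OC)[C@H]1O
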